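## Structural features

Kanzonol X (34) is a (3R)-isoflavan: a chroman, made of the aromatic ring A fused to the dihydropyran ring C, that carries the aromatic ring B on C3. Both arenes are 2-prenylresorcinol units. In ring A the prenylated carbon C8 lies between the ether carbon C8a (O1) and the phenolic carbon C7, C4a bears the C4 methylene, and C5 and C6 are unsubstituted. Ring B has hydroxyls on C2' and C4', prenyl on C3' and the bond to C3 on C1'. C3 is the only stereocentre, a benzylic methine with no stereogenic neighbour, and it is configurationally safe as long as neither C2 nor C4 is a carbonyl carbon. The fragile parts are three electron-rich phenols that each stand ortho to a prenyl group (acid converts such pairs into 2,2-dimethylchromans) and two trisubstituted alkenes that rule out hydrogenation, ozonolysis and strong acid. The real difficulty is regiochemical: each prenyl group must sit on the carbon between two oxygens, and the C8a oxygen must be distinguished from the three other phenolic oxygens so that it alone closes ring C. The key step uses the pattern C8a(O)–C8(prenyl)–C7(O) of ring A with the side chain on C4a: C8a, C6, C5 and C4a map onto a vinylketene, C8 and C7 onto a siloxyalkyne, and the annulation delivers C8a as the only free phenol.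

## Logic of the disconnections

34 to 33: the two acetal C–O bonds on the ring B oxygens are cut last. The free ortho-prenyl phenols are the most fragile form of the molecule, so they should exist only in the final flask. The forward step must cleave two aryl acetals without protonating a prenyl alkene.

33 to 31 (through 32): the O1–C2 bond of ring C and the O–Si bond at C7 are cut. This removes ring C and leaves an open chain between two arenes. The forward closure needs exactly one free phenol (C8a) and a leaving group on C2; 31 has both, and C3 is not a reacting centre.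

31 to 22 and 26: ring A is taken apart at C8–C8a, C6–C7 and C4a–C8a (the C5–C6 bond goes back to the carbonyl-to-carbene shift that precedes them). This is the largest simplification: a penta-substituted arene becomes an acyclic diazo enone and a seven-carbon alkyne, and every ring A substituent is placed by connectivity. The forward step needs the ketene to choose the ynol ether over three prenyl alkenes and needs C3 to survive light and heat.

26 to 23: the O–Si bond and the bond between the two alkyne carbons are cut. The oxygen-bearing carbon is the ester carbonyl and the prenyl-bearing carbon is a one-carbon insert. The forward step must add a carbenoid to an enolisable ester and silylate the ynolate on oxygen.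

22 to 20, then to 18 and 19: the C=N2 unit is removed and the C=C bond of the enone is cut. This reduces the diazo enone to a terminal alkene and a four-carbon ketone. The forward steps need metathesis at the monosubstituted alkene only, and diazo transfer to a methyl ketone that cannot be made by way of an acid chloride.

18 to 17, 16, and then 13 and 14: the C–Cl bond, the oxidation level of C2 and the C3–C4 bond are traced back. C3 becomes the α-carbon of an imide and is set by auxiliary-controlled alkylation with a three-carbon electrophile. The forward alkylation must give high facial selectivity with an α-aryl enolate and the reduction must not epimerise C3.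

13 to 10 and 11, and 10 to 8, then to 5 and 6: the N-acyl bond, the oxidation level of the side chain and the C1'–C3 bond are cut. Ring B is left as a simple arene plus a two-carbon electrophile. The forward steps need ring metalation ortho to an acetal oxygen in the presence of the prenyl group, and an oxidation that spares the alkene.

5 to 2 and 3, and 2 to 1: the C3'–prenyl bond and the two acetal O–C bonds are cut. The prenyl carbon is the one between the two oxygens, the preferred site of directed metalation, so no electrophilic substitution on a free phenol is needed.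

## Other disconnections considered

Alternative 1: The cut runs through ring C at C3–C4 and O1–C2, so that ring A appears as an ortho-quinone methide and ring B as an enolisable aldehyde.
- Forward key step: mild base would expel sulfinate from 3-(methoxymethoxy)-2-prenyl-6-[(phenylsulfonyl)methyl]phenol A1. The enamine formed from aldehyde 9 and a diarylprolinol silyl ether catalyst would add to the methide carbon, and the phenoxide would close on C2 to give the chroman-2-ol A2 as two anomers.
- In its favour: one catalytic step forms both ring C bonds and sets C3, the two arenes are prepared separately (9 is already on the chosen route), and no auxiliary is needed.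
- Against it here: in A2 the stereocentre is benzylic and α to a masked aldehyde, so ring–chain equilibration in the presence of amine and base can erode its configuration. Aldehyde 9 is an electron-rich arylacetaldehyde prone to self-condensation. C2 arrives one oxidation level too high, so the ring must be opened by hydride and closed again, or deoxygenated with silane and Lewis acid beside prenyl groups and acetals. A1 needs a ring A whose two oxygens are already differentiated by selective protection.
- Comparison: on structure the plans are equal in how the prenyl groups reach their positions (directed metalation), while the chosen plan gets the C8a/C7 differentiation from the annulation itself. On mechanism the alternative is the better in using catalytic enantiocontrol; the chosen plan is the better in keeping C3 away from any carbonyl group after step 7. On step economy the alternative is the better in longest linear sequence and about equal in total count once the lactol is corrected.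

Alternative 2: Ring B is cut at C1'–C6' and C3'–C4' and traced back to a saturated 1,3-dione.
- Forward key step: KOt-Bu would add the more substituted enolate carbon of 1-[(3R)-7-(methoxymethoxy)-8-prenylchroman-3-yl]propan-2-one A3 to methyl acrylate A4 and then condense the methyl carbon onto the ester, giving the 4-substituted cyclohexane-1,3-dione A5 (both epimers at C1'). C-prenylation between the carbonyls and dehydrogenation would complete ring B.
- In its favour: the ring B prenyl group is placed by enolate alkylation at the carbon between two carbonyls, and ring B needs no phenol protection, so the final acetal cleavage disappears. On both points the alternative is the better. The new centre C1' is erased on aromatisation, and C3, β to the carbonyls, is not acidic.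
- Against it here: the Michael step needs the methylene enolate and not the kinetic methyl enolate, and double addition competes. Dehydrogenation of a 2-prenyl-1,3-dione to a resorcinol needs an oxidant in a molecule with two prenyl alkenes and an electron-rich chroman, where allylic oxidation and oxidative cyclisation of the enol onto the prenyl group are likely competitors. A3 still requires ring A, ring C and C3 to be made first.
- Comparison: on structure both plans build one arene from open-chain carbons, but the chosen plan reaches the aromatic oxidation level by tautomerisation and needs no oxidant, which is the safer course. On mechanism an anionic cascade stands against a pericyclic one, and the two are equal in that regiochemistry follows from intrinsic polarity. On step economy the alternative is longer, since a chiral chroman ketone precedes its key step and prenylation, aromatisation and deprotection follow it.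

Alternative 3: The cuts are C3–C1' and C4–C4a, leaving a two-carbon vinylboron unit between the arenes.
- Forward key step: t-BuLi would convert 1-bromo-2,4-bis(methoxymethoxy)-3-prenylbenzene A6 into aryllithium 7, which adds to vinylboronic acid pinacol ester A7. Pd(OAc)2 with a MandyPhos ligand and NaOTf would then couple the ate complex with [6-bromo-3-(methoxymethoxy)-2-prenylphenoxy](tert-butyl)dimethylsilane A8. After oxidative addition to zerovalent palladium, the ring B aryl shifts from boron to C3 as C4–C4a forms, giving the secondary boronic ester A9. One-carbon homologation with retention, oxidation, desilylation, Mitsunobu closure and deprotection would follow.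
- In its favour: three components are joined in one catalytic enantioselective step and both aryl halides come from the same metalation chemistry. In convergence, in longest linear sequence and in using a catalyst in place of an auxiliary the alternative is the better.
- Against it here: both aryl partners carry ortho oxygen substituents next to prenyl groups, so the migrating group and the electrophile are hindered and the acetal oxygens can bind lithium and palladium. The enantioselectivity for such partners cannot be taken for granted. An aryl–palladium species may add to a prenyl alkene. The hindered benzylic boronate must be homologated without protodeboronation. A8 needs two different oxygen protecting groups on ring A.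
- Comparison: on structure both plans close ring C by joining a phenol oxygen to a primary carbon, which is equal, but the chosen plan receives the free C8a phenol from its key step. On mechanism the chosen key step has no ligand-controlled selectivity to tune, while the alternative replaces a stoichiometric auxiliary. On step economy the alternative is shorter before its key step, and the chosen plan is shorter after it (two steps against four).

Key step: step 12

Remarks on the chemistry (abbreviations: prenyl = 3-methylbut-2-enyl; MOM = methoxymethyl; Ar = 2,4-bis(methoxymethoxy)-3-prenylphenyl, the ring B aryl group):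
- Carbon count of the alkyne: an ester-to-ynolate homologation inserts one carbon, so the seven-carbon siloxyalkyne 26 must come from the six-carbon ester 23. Ethyl 5-methylhex-4-enoate would give the homoprenyl alkyne and would fit only a non-homologating ynolate synthesis.
- Design of the precursor: C2 is carried as a chloride from step 8. A silyl ether at C2 would need a selective alkyl-silyl cleavage beside an aryl silyl ether and then a Mitsunobu reaction; with the chloride the single free phenol of 31 closes ring C directly. Only a spectator group of 22 and 31 is changed; the bonds and the ring formed in the key step are the same.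
- Irradiation is placed above 300 nm so that only the diazo enone absorbs.
- Assumption: 6, 11, 14, 19 and 23 are taken as commercial.

## Route

Step 1
Reactants: 1 resorcinol
Product: 2 1,3-bis(methoxymethoxy)benzene
Conditions: MeOCH2Cl, i-Pr2NEt, CH2Cl2, 0 → 20 °C
Reagents that add atoms: chloromethyl methyl ether, COCCl
Why: Double O-alkylation of the phenol (Williamson-type acetal formation); the MOM ethers direct both later lithiations and withstand the basic, reductive, metathesis and photochemical steps that follow.

Step 2
Reactants: 2 1,3-bis(methoxymethoxy)benzene; 3 prenyl bromide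
Product: 5 1,3-bis(methoxymethoxy)-2-prenylbenzene, via aryllithium 4 (not isolated)
Conditions: n-BuLi, THF, 0 → 20 °C; CuI (10 mol %), then 3, −20 → 20 °C
Reagents that add atoms: none
Why: Directed ortho-metalation takes place at C2, the position flanked by both MOM ethers, and copper-assisted substitution at the primary carbon of 3 puts the prenyl group between the two oxygens without any electrophilic aromatic substitution.

Step 3
Reactants: 5 1,3-bis(methoxymethoxy)-2-prenylbenzene; 6 ethylene oxide
Product: 8 2-Ar-ethanol, via aryllithium 7 (not isolated)
Conditions: n-BuLi, TMEDA, THF, 0 °C; 6, −78 → 20 °C; H2O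
Reagents that add atoms: none
Why: A second directed ortho-metalation removes the ring proton next to a MOM ether (C4 and C6 are equivalent), and the aryllithium opens the epoxide to install the two carbons that become C3 and C2.

Step 4
Reactants: 8 2-Ar-ethanol
Product: 10 2-Ar-acetic acid, via arylacetaldehyde 9 (not isolated)
Conditions: TEMPO (20 mol %), PhI(OAc)2, MeCN–H2O, 20 °C
Reagents that add atoms: water, O
Why: Oxoammonium-catalysed (TEMPO) oxidation of the primary alcohol through the aldehyde hydrate to the acid; the conditions are free of chlorine oxidants and strong acid, so the prenyl alkene, the MOM ethers and the electron-rich ring should be left alone.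

Step 5
Reactants: 10 2-Ar-acetic acid; 11 (R)-4-benzyloxazolidin-2-one
Product: 13 (R)-4-benzyl-3-(2-Ar-acetyl)oxazolidin-2-one, via mixed pivalic anhydride 12 (not isolated)
Conditions: t-BuCOCl, Et3N, THF, −20 °C; then 11, LiCl, 20 °C
Reagents that add atoms: pivaloyl chloride, CC(C)(C)C(Cl)=O (its acyl group is found only in 12)
Why: N-Acylation of the auxiliary through the mixed anhydride, with LiCl and Et3N as the activating pair, avoids strong base at the acidic benzylic position.

Step 6
Reactants: 13 (R)-4-benzyl-3-(2-Ar-acetyl)oxazolidin-2-one; 14 allyl iodide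
Product: 16 (R)-4-benzyl-3-[(R)-2-Ar-pent-4-enoyl]oxazolidin-2-one, via sodium enolate 15 (not isolated)
Conditions: NaN(SiMe3)2, THF, −78 °C; 14, −78 → −40 °C
Reagents that add atoms: none
Why: Evans asymmetric alkylation: the chelated (Z)-sodium enolate is shielded on one face by the benzyl group of the (R)-auxiliary, so 14 enters from the other face and C3 is set as R (acyl > aryl > allyl); the low temperature and the reactive iodide limit epimerisation of the α-aryl imide.

Step 7
Reactants: 16 (R)-4-benzyl-3-[(R)-2-Ar-pent-4-enoyl]oxazolidin-2-one
Product: 17 (R)-2-Ar-pent-4-en-1-ol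
Conditions: LiBH4, MeOH (1 equiv), THF, 0 °C
Reagents that add atoms: none
Why: Hydride cleavage of the imide releases the primary alcohol and the recoverable auxiliary without enolisation; from here on C3 is no longer α to a carbonyl group and is configurationally secure.

Step 8
Reactants: 17 (R)-2-Ar-pent-4-en-1-ol
Product: 18 1-[(R)-1-chloropent-4-en-2-yl]-2,4-bis(methoxymethoxy)-3-prenylbenzene
Conditions: PPh3, CCl4, CH2Cl2, 20 → 40 °C
Reagents that add atoms: carbon tetrachloride, ClC(Cl)(Cl)Cl
Why: Appel reaction: SN2 displacement of the oxyphosphonium at the primary carbon under neutral conditions, with no change at C3; the chloride is the latent leaving group for ring C and is inert to the next four steps.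

Step 9
Reactants: 18 1-[(R)-1-chloropent-4-en-2-yl]-2,4-bis(methoxymethoxy)-3-prenylbenzene; 19 methyl vinyl ketone
Product: 20 (R,E)-7-chloro-6-Ar-hept-3-en-2-one
Conditions: RuCl2(H2IMes)(=CH-C6H4-2-O-i-Pr) (second-generation Hoveyda–Grubbs catalyst, 5 mol %), 19 (5 equiv), CH2Cl2, 40 °C
Reagents that add atoms: none
Why: Olefin cross-metathesis of a monosubstituted alkene with an electron-poor enone partner should give the (E)-enone; the trisubstituted prenyl alkene reacts far more slowly with the ruthenium alkylidene.

Step 10
Reactants: 20 (R,E)-7-chloro-6-Ar-hept-3-en-2-one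
Product: 22 (R,E)-7-chloro-1-diazo-6-Ar-hept-3-en-2-one, via trifluoroacetyl diketone 21 (not isolated)
Conditions: LiN(SiMe3)2, THF, −78 °C; CF3CO2CH2CF3; then MeSO2N3, Et3N, H2O, MeCN, 20 °C
Reagents that add atoms: methanesulfonyl azide, CS(=O)(=O)N=[N+]=[N-]; 2,2,2-trifluoroethyl trifluoroacetate, O=C(OCC(F)(F)F)C(F)(F)F (its acyl group is found only in 21)
Why: Detrifluoroacetylative diazo transfer: the kinetic methyl enolate is trifluoroacetylated and the activated diketone takes the diazo group from the sulfonyl azide with loss of the trifluoroacetyl group; this avoids the acid chloride–diazomethane route, which fails for enones through dipolar cycloaddition.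

Step 11
Reactants: 23 ethyl 4-methylpent-3-enoate
Product: 26 triisopropyl(5-methylhex-4-en-1-ynyloxy)silane, via dibromo enolate 24 (not isolated), via lithium ynolate 25 (not isolated)
Conditions: CH2Br2, lithium 2,2,6,6-tetramethylpiperidide, THF, −78 °C; 23; LiN(SiMe3)2; n-BuLi, −78 → 20 °C; i-Pr3SiCl, −78 → 0 °C
Reagents that add atoms: dibromomethane, BrCBr; chlorotriisopropylsilane, CC(C)[Si](Cl)(C(C)C)C(C)C
Why: Kowalski ester homologation halted at the ynolate: addition of LiCHBr2, enolisation, bromine–lithium exchange and 1,2-shift of the prenyl group to the carbenoid carbon give 25, and the bulky silyl chloride reacts at oxygen.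

Step 12
Reactants: 22 (R,E)-7-chloro-1-diazo-6-Ar-hept-3-en-2-one; 26 triisopropyl(5-methylhex-4-en-1-ynyloxy)silane
Product: 31 (R)-2-(3-chloro-2-Ar-propyl)-6-prenyl-5-(triisopropylsilyloxy)phenol, via vinylketene 27 (not isolated), via vinylcyclobutenone 28 (not isolated), via dienylketene 29 (not isolated), via cyclohexadienone 30 (not isolated)
Conditions: 26 (1.5 equiv), hν (350–365 nm, Pyrex), ClCH2CH2Cl, 20 °C; then 80 °C
Reagents that add atoms: none
Why: This is the Danheiser benzannulation in its diazo ketone form, a known reaction of α'-diazo enones with siloxyalkynes. Light absorbed by the diazo enone expels N2 and the alkenyl group shifts to the former diazo carbon (photochemical Wolff rearrangement, forming C5–C6) to give vinylketene 27. The electrophilic ketene carbon (C8a) is attacked by the nucleophilic prenyl-bearing carbon of 26 (C8) and the ketene α-carbon (C6) bonds to the oxygen-bearing alkyne carbon (C7), a regiospecific [2+2] cycloaddition that gives the 4-vinylcyclobutenone 28. On heating, 28 opens by reversible conrotatory four-electron electrocyclic cleavage to dienylketene 29, and the isomer with the vinyl group cis to the ketene closes ring A by thermal disrotatory six-electron electrocyclisation (C4a–C8a) to cyclohexadienone 30, which tautomerises to phenol 31. No stereocentre is created: the sp3 ring carbons of 28 and 30 are transient and are erased on aromatisation, and C3 is two bonds away from any reacting atom under neutral conditions. Regioselectivity rests on the polarity of the ketene and the ynol ether, so the prenyl group must end up between the two oxygens, the silyl ether on C7 and the free hydroxyl on C8a. Chemoselectivity for 26 over the three prenyl alkenes rests on the far higher nucleophilicity of the ynol ether, used in excess, and irradiation above 300 nm keeps the alkoxyarenes, the alkyl chloride and the ortho-prenyl phenol (formed mainly in the dark thermal stage) unexcited.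

Step 13
Reactants: 31 (R)-2-(3-chloro-2-Ar-propyl)-6-prenyl-5-(triisopropylsilyloxy)phenol
Product: 33 (3R)-3-Ar-8-prenylchroman-7-ol, via silyl ether chroman 32 (not isolated)
Conditions: K2CO3, NaI (10 mol %), DMF, 60 °C; then Bu4NF, THF, 20 °C; H2O
Reagents that add atoms: none
Why: Intramolecular Williamson etherification: the only free phenoxide displaces the primary chloride (iodide in situ) in a 6-exo-tet closure that forms O1–C2 without touching C3; fluoride then removes the aryl silyl ether in the same flask while the MOM ethers of ring B stay on.

Step 14
Reactants: 33 (3R)-3-Ar-8-prenylchroman-7-ol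
Product: 34 Kanzonol X
Conditions: HCl (3 M aq.), MeOH, 20 → 40 °C, argon
Reagents that add atoms: none
Why: Acid-catalysed acetal exchange with methanol releases the two ring B phenols; dilute acid, moderate temperature and short exposure are chosen because phenols ortho to prenyl groups cyclise under stronger acid.

## Compound list

1 | resorcinol (benzene-1,3-diol) | Oc1cccc(O)c1 | starting material
2 | 1,3-bis(methoxymethoxy)benzene | COCOc1cccc(OCOC)c1 | intermediate
3 | prenyl bromide (1-bromo-3-methylbut-2-ene) | CC(C)=CCBr | starting material
4 | [2,6-bis(methoxymethoxy)phenyl]lithium (formed in the flask) | [Li]c1c(OCOC)cccc1OCOC | intermediate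
5 | 1,3-bis(methoxymethoxy)-2-(3-methylbut-2-enyl)benzene | COCOc1cccc(OCOC)c1CC=C(C)C | intermediate
6 | ethylene oxide (oxirane) | C1CO1 | starting material
7 | [2,4-bis(methoxymethoxy)-3-(3-methylbut-2-enyl)phenyl]lithium (formed in the flask) | [Li]c1ccc(OCOC)c(CC=C(C)C)c1OCOC | intermediate
8 | 2-[2,4-bis(methoxymethoxy)-3-(3-methylbut-2-enyl)phenyl]ethanol | OCCc1ccc(OCOC)c(CC=C(C)C)c1OCOC | intermediate
9 | 2-[2,4-bis(methoxymethoxy)-3-(3-methylbut-2-enyl)phenyl]acetaldehyde (formed in the flask) | O=CCc1ccc(OCOC)c(CC=C(C)C)c1OCOC | intermediate
10 | 2-[2,4-bis(methoxymethoxy)-3-(3-methylbut-2-enyl)phenyl]acetic acid | OC(=O)Cc1ccc(OCOC)c(CC=C(C)C)c1OCOC | intermediate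
11 | (R)-4-benzyloxazolidin-2-one | O=C1N[C@H](Cc2ccccc2)CO1 | starting material
12 | 2-[2,4-bis(methoxymethoxy)-3-(3-methylbut-2-enyl)phenyl]acetic pivalic anhydride (formed in the flask) | CC(C)(C)C(=O)OC(=O)Cc1ccc(OCOC)c(CC=C(C)C)c1OCOC | intermediate
13 | (R)-4-benzyl-3-{2-[2,4-bis(methoxymethoxy)-3-(3-methylbut-2-enyl)phenyl]acetyl}oxazolidin-2-one | O=C1OC[C@@H](Cc2ccccc2)N1C(=O)Cc1ccc(OCOC)c(CC=C(C)C)c1OCOC | intermediate
14 | allyl iodide (3-iodoprop-1-ene) | C=CCI | starting material
15 | sodium (Z)-enolate of 13 (formed in the flask) | [Na]O/C(=C\c1ccc(OCOC)c(CC=C(C)C)c1OCOC)N1[C@H](Cc2ccccc2)COC1=O | intermediate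
16 | (R)-4-benzyl-3-{(R)-2-[2,4-bis(methoxymethoxy)-3-(3-methylbut-2-enyl)phenyl]pent-4-enoyl}oxazolidin-2-one | O=C1OC[C@@H](Cc2ccccc2)N1C(=O)[C@H](CC=C)c1ccc(OCOC)c(CC=C(C)C)c1OCOC | intermediate
17 | (R)-2-[2,4-bis(methoxymethoxy)-3-(3-methylbut-2-enyl)phenyl]pent-4-en-1-ol | OC[C@H](CC=C)c1ccc(OCOC)c(CC=C(C)C)c1OCOC | intermediate
18 | 1-[(R)-1-chloropent-4-en-2-yl]-2,4-bis(methoxymethoxy)-3-(3-methylbut-2-enyl)benzene | ClC[C@H](CC=C)c1ccc(OCOC)c(CC=C(C)C)c1OCOC | intermediate
19 | methyl vinyl ketone (but-3-en-2-one) | C=CC(C)=O | starting material
20 | (R,E)-7-chloro-6-[2,4-bis(methoxymethoxy)-3-(3-methylbut-2-enyl)phenyl]hept-3-en-2-one | ClC[C@H](C/C=C/C(C)=O)c1ccc(OCOC)c(CC=C(C)C)c1OCOC | intermediate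
21 | (R,E)-9-chloro-1,1,1-trifluoro-8-[2,4-bis(methoxymethoxy)-3-(3-methylbut-2-enyl)phenyl]non-5-ene-2,4-dione (formed in the flask) | ClC[C@H](C/C=C/C(=O)CC(=O)C(F)(F)F)c1ccc(OCOC)c(CC=C(C)C)c1OCOC | intermediate
22 | (R,E)-7-chloro-1-diazo-6-[2,4-bis(methoxymethoxy)-3-(3-methylbut-2-enyl)phenyl]hept-3-en-2-one | ClC[C@H](C/C=C/C(=O)C=[N+]=[N-])c1ccc(OCOC)c(CC=C(C)C)c1OCOC | intermediate
23 | ethyl 4-methylpent-3-enoate | CCOC(=O)CC=C(C)C | starting material
24 | lithium 1,1-dibromo-5-methylhexa-1,4-dien-2-olate (formed in the flask) | [Li]OC(CC=C(C)C)=C(Br)Br | intermediate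
25 | lithium 5-methylhex-4-en-1-yn-1-olate (formed in the flask) | [Li]OC#CCC=C(C)C | intermediate
26 | triisopropyl(5-methylhex-4-en-1-ynyloxy)silane | CC(C)=CCC#CO[Si](C(C)C)(C(C)C)C(C)C | intermediate
27 | (R,E)-7-chloro-6-[2,4-bis(methoxymethoxy)-3-(3-methylbut-2-enyl)phenyl]hepta-1,3-dien-1-one, the vinylketene (formed in the flask) | ClC[C@H](C/C=C/C=C=O)c1ccc(OCOC)c(CC=C(C)C)c1OCOC | intermediate
28 | 4-{(1E,4R)-5-chloro-4-[2,4-bis(methoxymethoxy)-3-(3-methylbut-2-enyl)phenyl]pent-1-enyl}-2-(3-methylbut-2-enyl)-3-(triisopropylsilyloxy)cyclobut-2-en-1-one, both epimers at the ring carbon (formed in the flask) | O=C1C(CC=C(C)C)=C(O[Si](C(C)C)(C(C)C)C(C)C)C1/C=C/C[C@@H](CCl)c1ccc(OCOC)c(CC=C(C)C)c1OCOC | intermediate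
29 | (3E,5E,8R)-9-chloro-8-[2,4-bis(methoxymethoxy)-3-(3-methylbut-2-enyl)phenyl]-2-(3-methylbut-2-enyl)-3-(triisopropylsilyloxy)nona-1,3,5-trien-1-one, the dienylketene (formed in the flask) | O=C=C(CC=C(C)C)/C(O[Si](C(C)C)(C(C)C)C(C)C)=C\C=C\C[C@@H](CCl)c1ccc(OCOC)c(CC=C(C)C)c1OCOC | intermediate
30 | 6-{(R)-3-chloro-2-[2,4-bis(methoxymethoxy)-3-(3-methylbut-2-enyl)phenyl]propyl}-2-(3-methylbut-2-enyl)-3-(triisopropylsilyloxy)cyclohexa-2,4-dien-1-one, both epimers at C6 (formed in the flask) | O=C1C(CC=C(C)C)=C(O[Si](C(C)C)(C(C)C)C(C)C)C=CC1C[C@@H](CCl)c1ccc(OCOC)c(CC=C(C)C)c1OCOC | intermediate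
31 | (R)-2-{3-chloro-2-[2,4-bis(methoxymethoxy)-3-(3-methylbut-2-enyl)phenyl]propyl}-6-(3-methylbut-2-enyl)-5-(triisopropylsilyloxy)phenol | ClC[C@H](Cc1ccc(O[Si](C(C)C)(C(C)C)C(C)C)c(CC=C(C)C)c1O)c1ccc(OCOC)c(CC=C(C)C)c1OCOC | intermediate
32 | triisopropyl{[(3R)-3-[2,4-bis(methoxymethoxy)-3-(3-methylbut-2-enyl)phenyl]-8-(3-methylbut-2-enyl)chroman-7-yl]oxy}silane (formed in the flask) | CC(C)=CCc1c(OCOC)ccc([C@@H]2COc3c(ccc(O[Si](C(C)C)(C(C)C)C(C)C)c3CC=C(C)C)C2)c1OCOC | intermediate
33 | (3R)-3-[2,4-bis(methoxymethoxy)-3-(3-methylbut-2-enyl)phenyl]-8-(3-methylbut-2-enyl)chroman-7-ol | CC(C)=CCc1c(OCOC)ccc([C@@H]2COc3c(ccc(O)c3CC=C(C)C)C2)c1OCOC | intermediate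
34 | Kanzonol X, 4-[(3R)-7-hydroxy-8-(3-methylbut-2-enyl)chroman-3-yl]-2-(3-methylbut-2-enyl)benzene-1,3-diol | CC(C)=CCc1c(O)ccc([C@@H]2COc3c(ccc(O)c3CC=C(C)C)C2)c1O | target

## Step count and least certain steps

Total: 14 steps. Longest linear sequence: 13 steps (steps 1–10 and 12–14); step 11 is the one-step side branch to 26.

Step 12 (key step). The ketene may be consumed by paths other than cycloaddition to the ynol ether: addition to a prenyl alkene, dimerisation, or acylation of the phenol as it forms. Photochemical degradation is also possible if chromophores other than the diazo enone absorb. The cause is a high-energy electrophile generated in a molecule with three other π-nucleophiles. The fallback generates the same ketene thermally and in the dark. It sets out from 18 and uses 26.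
- Cross-metathesis of 18 with but-3-enoic acid (same ruthenium catalyst) would give (R,E)-7-chloro-6-Ar-hept-3-enoic acid F1.
- 1-Chloro-N,N,2-trimethylprop-1-enylamine in CH2Cl2 would convert it under neutral conditions into (R,E)-7-chloro-6-Ar-hept-3-enoyl chloride F2.
- Slow addition of Et3N to F2 and 26 in toluene at 20 °C would form vinylketene 27 by dehydrochlorination at the doubly activated α-carbon and trap it as 28. After filtration of the ammonium salt, heating at 80 °C would lead through 29 and 30 to 31, where the route is rejoined.

Step 11. The β,γ-unsaturated ester has doubly activated α-protons, so the lithium carbenoid or amide may enolise it instead of adding to the carbonyl, and the double bond may drift into conjugation. The fallback makes the ynolate by oxidation of an acetylide and sets out from 3.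
- Copper-catalysed coupling of 3 with ethynyltrimethylsilane (CuI, K2CO3, NaI, DMF) would give trimethyl(5-methylhex-4-en-1-ynyl)silane F3.
- K2CO3 in MeOH would give 5-methylhex-4-en-1-yne F4.
- n-BuLi would give (5-methylhex-4-en-1-ynyl)lithium F5, which lithium tert-butyl peroxide oxidises to the ynolate 25. Silylation with i-Pr3SiOTf rejoins the route at 26.

Step 3. The benzylic and allylic CH2 of the prenyl group lies between two directing groups, so deprotonation there may compete with ring metalation; the hindered aryllithium may also open the epoxide sluggishly. The fallback fixes the metalation site by halogen–lithium exchange and sets out from 2.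
- N-Bromosuccinimide in MeCN would give 1-bromo-2,4-bis(methoxymethoxy)benzene F6.
- LiN(i-Pr)2 at −78 °C would remove the proton between the two MOM ethers to give [3-bromo-2,6-bis(methoxymethoxy)phenyl]lithium F7.
- CuI and 3 would give 1-bromo-2,4-bis(methoxymethoxy)-3-prenylbenzene F8 (the same bromide as A6).
- Bromine–lithium exchange with n-BuLi at −78 °C would deliver aryllithium 7 regiospecifically, which is carried on with 6 to 8 as in step 3.

Step 9. The ruthenium alkylidene may engage the prenyl alkene (with extrusion of isobutene) and turnover with the enone may be slow, because the substrate offers a second, if less reactive, alkene. The fallback builds the enone by carbonyl olefination and sets out from 13.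
- Enolate 15, formed as in step 6, would be alkylated with tert-butyl bromoacetate to tert-butyl (R)-4-[(R)-4-benzyl-2-oxooxazolidin-3-yl]-3-Ar-4-oxobutanoate F9.
- LiBH4 would reduce the imide selectively to tert-butyl (R)-3-Ar-4-hydroxybutanoate F10.
- PPh3 and CCl4 would give tert-butyl (R)-3-Ar-4-chlorobutanoate F11.
- i-Bu2AlH at −78 °C would give (R)-3-Ar-4-chlorobutanal F12.
- Horner–Wadsworth–Emmons olefination with diethyl (3-diazo-2-oxopropyl)phosphonate (NaH, THF, 0 °C) would give the (E)-diazo enone 22 directly, bypassing steps 9 and 10.

Step 14. While the acetals are cleaved, a phenol may cyclise onto its ortho prenyl group (2,2-dimethylchroman formation), or methanol or HCl may add to an alkene, because the liberated phenols and the trisubstituted alkenes are both acid-sensitive. The fallback uses no Brønsted acid and sets out from 33.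
- Me3SiOTf and 2,2'-bipyridyl in MeCN at 0 °C would convert the aryl MOM ethers into aryl silyl ethers, with the methoxymethyl cation captured on the pyridine nitrogen, and would silylate the 7-hydroxyl. The product is trimethyl{[(3R)-3-[2,4-bis(trimethylsilyloxy)-3-prenylphenyl]-8-prenylchroman-7-yl]oxy}silane F13.
- K2CO3 in MeOH at 0 °C would remove the three silyl groups and give 34.

## Further compounds

F1 | step 12 | (R,E)-7-chloro-6-[2,4-bis(methoxymethoxy)-3-(3-methylbut-2-enyl)phenyl]hept-3-enoic acid | OC(=O)C/C=C/C[C@@H](CCl)c1ccc(OCOC)c(CC=C(C)C)c1OCOC
F2 | step 12 | (R,E)-7-chloro-6-[2,4-bis(methoxymethoxy)-3-(3-methylbut-2-enyl)phenyl]hept-3-enoyl chloride | ClC(=O)C/C=C/C[C@@H](CCl)c1ccc(OCOC)c(CC=C(C)C)c1OCOC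
F3 | step 11 | trimethyl(5-methylhex-4-en-1-ynyl)silane | CC(C)=CCC#C[Si](C)(C)C
F4 | step 11 | 5-methylhex-4-en-1-yne | CC(C)=CCC#C
F5 | step 11 | (5-methylhex-4-en-1-ynyl)lithium | [Li]C#CCC=C(C)C
F6 | step 3 | 1-bromo-2,4-bis(methoxymethoxy)benzene | COCOc1ccc(Br)c(OCOC)c1
F7 | step 3 | [3-bromo-2,6-bis(methoxymethoxy)phenyl]lithium | [Li]c1c(OCOC)ccc(Br)c1OCOC
F8 | step 3 | 1-bromo-2,4-bis(methoxymethoxy)-3-(3-methylbut-2-enyl)benzene | COCOc1ccc(Br)c(OCOC)c1CC=C(C)C
F9 | step 9 | tert-butyl (R)-4-[(R)-4-benzyl-2-oxooxazolidin-3-yl]-3-[2,4-bis(methoxymethoxy)-3-(3-methylbut-2-enyl)phenyl]-4-oxobutanoate | O=C1OC[C@@H](Cc2ccccc2)N1C(=O)[C@H](CC(=O)OC(C)(C)C)c1ccc(OCOC)c(CC=C(C)C)c1OCOC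
F10 | step 9 | tert-butyl (R)-3-[2,4-bis(methoxymethoxy)-3-(3-methylbut-2-enyl)phenyl]-4-hydroxybutanoate | OC[C@H](CC(=O)OC(C)(C)C)c1ccc(OCOC)c(CC=C(C)C)c1OCOC
F11 | step 9 | tert-butyl (R)-3-[2,4-bis(methoxymethoxy)-3-(3-methylbut-2-enyl)phenyl]-4-chlorobutanoate | ClC[C@H](CC(=O)OC(C)(C)C)c1ccc(OCOC)c(CC=C(C)C)c1OCOC
F12 | step 9 | (R)-3-[2,4-bis(methoxymethoxy)-3-(3-methylbut-2-enyl)phenyl]-4-chlorobutanal | ClC[C@H](CC=O)c1ccc(OCOC)c(CC=C(C)C)c1OCOC
F13 | step 14 | trimethyl{[(3R)-3-[2,4-bis(trimethylsilyloxy)-3-(3-methylbut-2-enyl)phenyl]-8-(3-methylbut-2-enyl)chroman-7-yl]oxy}silane | CC(C)=CCc1c(O[Si](C)(C)C)ccc([C@@H]2COc3c(ccc(O[Si](C)(C)C)c3CC=C(C)C)C2)c1O[Si](C)(C)C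
A1 | alternative 1 | 3-(methoxymethoxy)-2-(3-methylbut-2-enyl)-6-[(phenylsulfonyl)methyl]phenol | O=S(=O)(Cc1ccc(OCOC)c(CC=C(C)C)c1O)c1ccccc1
A2 | alternative 1 | (3R)-7-(methoxymethoxy)-3-[2,4-bis(methoxymethoxy)-3-(3-methylbut-2-enyl)phenyl]-8-(3-methylbut-2-enyl)chroman-2-ol, both anomers at C2 | CC(C)=CCc1c(OCOC)ccc([C@@H]2C(O)Oc3c(ccc(OCOC)c3CC=C(C)C)C2)c1OCOC
A3 | alternative 2 | 1-[(3R)-7-(methoxymethoxy)-8-(3-methylbut-2-enyl)chroman-3-yl]propan-2-one | CC(=O)C[C@@H]1COc2c(CC=C(C)C)c(OCOC)ccc2C1
A4 | alternative 2 | methyl acrylate | C=CC(=O)OC
A5 | alternative 2 | 4-[(R)-7-(methoxymethoxy)-8-(3-methylbut-2-enyl)chroman-3-yl]cyclohexane-1,3-dione, both epimers at C1' | O=C1CC(=O)C(CC1)[C@@H]2COc3c(CC=C(C)C)c(OCOC)ccc3C2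
A6 | alternative 3 | 1-bromo-2,4-bis(methoxymethoxy)-3-(3-methylbut-2-enyl)benzene | COCOc1ccc(Br)c(OCOC)c1CC=C(C)C
A7 | alternative 3 | vinylboronic acid pinacol ester (4,4,5,5-tetramethyl-2-vinyl-1,3,2-dioxaborolane) | C=CB1OC(C)(C)C(C)(C)O1
A8 | alternative 3 | [6-bromo-3-(methoxymethoxy)-2-(3-methylbut-2-enyl)phenoxy](tert-butyl)dimethylsilane | CC(C)(C)[Si](C)(C)Oc1c(Br)ccc(OCOC)c1CC=C(C)C
A9 | alternative 3 | (R)-2-{1-[2,4-bis(methoxymethoxy)-3-(3-methylbut-2-enyl)phenyl]-2-[2-(tert-butyldimethylsilyloxy)-4-(methoxymethoxy)-3-(3-methylbut-2-enyl)phenyl]ethyl}-4,4,5,5-tetramethyl-1,3,2-dioxaborolane | CC1(C)OB(OC1(C)C)[C@H](Cc1ccc(OCOC)c(CC=C(C)C)c1O[Si](C)(C)C(C)(C)C)c1ccc(OCOC)c(CC=C(C)C)c1OCOC
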